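**Plan**

1. Cuts: the central CH–CH single bond of the polyene (Suzuki–Miyaura); the O–C8 bond of the 2,5-dihydrofuran; C8–H together with the C6–O bond of an epoxide (reductive opening of an alkynyl epoxide); the alkyne–butenolide bond and the lactone C–O/C–C bonds (Sonogashira, Sonogashira–lactonisation); the cyclohexenyl–alkyne bond (Sonogashira).
2. Forward: both six-membered rings come intact from (−)-actinol. The butenolide is closed on a C7 enyne boronate, the epoxy-alkyne is attached, the epoxide is opened to an allenol, and the dihydrofuran is closed last. The eastern dienynyl iodide is then coupled and the two silyl ethers are removed.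
3. Stereochemistry: both carbinol centres from actinol; C5 from a tartrate-controlled epoxidation anti to the silyloxy group; the C6 epoxide centre is traded for an allene axis (anti-SN2′ Pd–H) and the axis for C8 in the gold-catalysed closure. Alkene geometry comes from the (E)-enynol, two chromium(II) homologations, anti-addition in the lactonisation (Z-ylidene) and stereoretentive couplings.
4. Enabling feature: in the hexahydrobenzofuran the ring alkene C6=C7 is exocyclic to the cyclohexane and sits between the tertiary C5–O carbon and the allylic C8–O carbon. The ring is therefore the cycloisomer of a 2-hydroxy-vinylidenecyclohexane (a tertiary α-allenol), and that allene is the reduction product of a C5–C6 epoxide carrying an alkyne on C6.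

Key step: step 17

Remark: carotenoid numbering is used for the western end group (C3 carbinol, C5 oxygen-bearing quaternary carbon, C6 sp2 ring-fusion carbon, C7 ring =CH, C8 the O–CH on the butenolide). Compounds 1, 5 and 16 and all reagents are taken as commercial. The allene axis of 21 is written with the extended-tetrahedral SMILES tag.

**Route**

Step 1
Reactants: 1 (4R,6R)-4-hydroxy-2,2,6-trimethylcyclohexanone ((−)-actinol)
Product: 2 (4R,6R)-4-(tert-butyldimethylsilyloxy)-2,2,6-trimethylcyclohexanone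
Conditions: TBSCl, imidazole, DMF, rt
Reagents that add atoms: tert-butyldimethylsilyl chloride, C[Si](C)(Cl)C(C)(C)C
Why: Standard silyl ether protection of the secondary alcohol; no stereocentre is touched.

Step 2
Reactants: 2 (4R,6R)-4-(tert-butyldimethylsilyloxy)-2,2,6-trimethylcyclohexanone
Product: 4 (4R)-4-(tert-butyldimethylsilyloxy)-2,6,6-trimethylcyclohex-1-en-1-yl trifluoromethanesulfonate, via potassium enolate 3 (not isolated)
Conditions: KHMDS, THF, −78 °C; then PhNTf2, −78 to 0 °C
Reagents that add atoms: N-phenyl-bis(trifluoromethanesulfonimide), O=S(=O)(N(c1ccccc1)S(=O)(=O)C(F)(F)F)C(F)(F)F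
Why: Enolate O-triflation; only the methyl-bearing α-carbon has a hydrogen, so a single tetrasubstituted enol triflate can form and the expendable methyl stereocentre is erased.

Step 3
Reactants: 4 the enol triflate; 5 (E)-3-methylpent-2-en-4-yn-1-ol
Product: 6 (2E)-5-[(4R)-4-(tert-butyldimethylsilyloxy)-2,6,6-trimethylcyclohex-1-en-1-yl]-3-methylpent-2-en-4-yn-1-ol
Conditions: Pd(PPh3)4 (cat.), CuI (cat.), i-Pr2NH, DMF, rt to 50 °C
Reagents that add atoms: none
Why: Sonogashira coupling of the enol triflate with the terminal alkyne; the E geometry is carried in from 5 and the free primary alcohol is tolerated.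

Step 4
Reactants: 6 the C15 enynol
Product: 7 (2E)-5-[(4R)-4-(tert-butyldimethylsilyloxy)-2,6,6-trimethylcyclohex-1-en-1-yl]-3-methylpent-2-en-4-ynal
Conditions: MnO2, CH2Cl2, rt, dark
Reagents that add atoms: none
Why: Chemoselective MnO2 oxidation of the allylic alcohol to the enal without change of alkene geometry.

Step 5
Reactants: 7 the C15 enynal
Product: 8 (1E,3E)-1-iodo-4-methyl-6-[(4R)-4-(tert-butyldimethylsilyloxy)-2,6,6-trimethylcyclohex-1-en-1-yl]hexa-1,3-dien-5-yne
Conditions: CrCl2, CHI3, THF/dioxane, 0 °C to rt, dark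
Reagents that add atoms: iodoform, IC(I)I
Why: Takai iodo-olefination; the gem-dichromium reagent adds to the aldehyde and eliminates to the (E)-vinyl iodide, the alkyne and silyl ether being inert to Cr(II).

Step 6
Reactants: 4 the enol triflate
Product: 9 methyl (4R)-4-(tert-butyldimethylsilyloxy)-2,6,6-trimethylcyclohex-1-ene-1-carboxylate
Conditions: Pd(OAc)2 (cat.), PPh3, CO (1 atm), MeOH, Et3N, DMF, 60 °C
Reagents that add atoms: carbon monoxide, [C-]#[O+]; methanol, CO
Why: Palladium-catalysed alkoxycarbonylation of the enol triflate (oxidative addition, CO insertion, methanolysis) puts the C7 carbon on C6.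

Step 7
Reactants: 9 the methyl ester
Product: 10 [(4R)-4-(tert-butyldimethylsilyloxy)-2,6,6-trimethylcyclohex-1-en-1-yl]methanol
Conditions: DIBAL-H, CH2Cl2, −78 °C; Rochelle salt work-up
Reagents that add atoms: none
Why: DIBAL-H reduction of the conjugated ester gives the allylic alcohol that is needed to direct the epoxidation.

Step 8
Reactants: 10 the allylic alcohol
Product: 11 [(1R,4S,6R)-4-(tert-butyldimethylsilyloxy)-2,2,6-trimethyl-7-oxabicyclo[4.1.0]heptan-1-yl]methanol (epoxide anti to the silyloxy group)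
Conditions: Ti(Oi-Pr)4, D-(−)-diethyl tartrate, t-BuOOH, 4 Å MS, CH2Cl2, −20 °C
Reagents that add atoms: tert-butyl hydroperoxide, CC(C)(C)OO
Why: Katsuki–Sharpless asymmetric epoxidation; with D-(−)-tartrate the peroxide oxygen is delivered to the alkene face anti to the C3 silyloxy group, which sets C5 (R) and the temporary C6 centre under reagent control.

Step 9
Reactants: 11 the epoxy alcohol
Product: 12 (1S,4S,6R)-4-(tert-butyldimethylsilyloxy)-2,2,6-trimethyl-7-oxabicyclo[4.1.0]heptane-1-carbaldehyde
Conditions: TPAP (cat.), NMO, 4 Å MS, CH2Cl2, rt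
Reagents that add atoms: none
Why: Ley–Griffith oxidation is neutral, so the acid-labile tetrasubstituted epoxide survives and the non-enolisable epoxy aldehyde cannot epimerise.

Step 10
Reactants: 12 the epoxy aldehyde
Product: 13 (1R,4S,6R)-4-(tert-butyldimethylsilyloxy)-1-ethynyl-2,2,6-trimethyl-7-oxabicyclo[4.1.0]heptane
Conditions: dimethyl (1-diazo-2-oxopropyl)phosphonate, K2CO3, MeOH, 0 °C to rt
Reagents that add atoms: Ohira–Bestmann reagent, COP(=O)(OC)C(=[N+]=[N-])C(C)=O
Why: Ohira–Bestmann (Seyferth–Gilbert) homologation turns the aldehyde into the terminal alkyne under mild carbonate conditions that leave the epoxide and its stereocentres intact.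

Step 11
Reactants: 5 (E)-3-methylpent-2-en-4-yn-1-ol
Product: 14 (E)-3-methylpent-2-en-4-ynal
Conditions: MnO2, CH2Cl2, rt; used as a solution
Reagents that add atoms: none
Why: MnO2 oxidation of the allylic alcohol; the volatile enynal is carried on in solution.

Step 12
Reactants: 14 (E)-3-methylpent-2-en-4-ynal
Product: 15 2-[(1E,3E)-4-methylhexa-1,3-dien-5-yn-1-yl]-4,4,5,5-tetramethyl-1,3,2-dioxaborolane
Conditions: CrCl2, Cl2CHBpin, LiI, THF, rt
Reagents that add atoms: 2-(dichloromethyl)-4,4,5,5-tetramethyl-1,3,2-dioxaborolane, ClC(Cl)B1OC(C)(C)C(C)(C)O1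
Why: Takai–Utimoto boryl-olefination; the gem-dichromium boronate adds to the enal and eliminates to the (E)-alkenylboronate, and the terminal alkyne is inert to Cr(II).

Step 13
Reactants: 16 propiolic acid
Product: 17 (E)-2,3-dibromoprop-2-enoic acid
Conditions: Br2, CH2Cl2, 0 °C to rt, dark
Reagents that add atoms: bromine, BrBr
Why: Anti addition of bromine to the alkyne gives the (E)-dibromide, in which the C3 bromine is cis to the carboxyl group as the lactonisation requires.

Step 14
Reactants: 17 (E)-2,3-dibromoprop-2-enoic acid; 15 the dienynyl boronate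
Product: 19 (5Z)-3-bromo-5-[(2E,4E)-2-methyl-5-(4,4,5,5-tetramethyl-1,3,2-dioxaborolan-2-yl)penta-2,4-dien-1-ylidene]furan-2(5H)-one, via bromoenynoic acid 18 (not isolated)
Conditions: PdCl2(PPh3)2 (cat.), CuI (cat.), Et3N, MeCN, rt
Reagents that add atoms: none
Why: Tandem Sonogashira coupling at the more reactive β-bromide, then 5-exo-dig anti-addition of the carboxylate to the alkyne, closes the butenolide as the (Z)-ylidene isomer and leaves the α-bromide and the boronate for later couplings.

Step 15
Reactants: 13 the ethynyl epoxide; 19 the bromobutenolide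
Product: 20 (5Z)-3-{[(1R,4S,6R)-4-(tert-butyldimethylsilyloxy)-2,2,6-trimethyl-7-oxabicyclo[4.1.0]heptan-1-yl]ethynyl}-5-[(2E,4E)-2-methyl-5-(pinacolatoboryl)penta-2,4-dien-1-ylidene]furan-2(5H)-one
Conditions: PdCl2(PPh3)2 (cat.), CuI (cat.), i-Pr2NEt, THF, rt
Reagents that add atoms: none
Why: Sonogashira coupling of the activated α-bromobutenolide with the terminal alkyne; oxidative addition to the vinyl bromide should outrun ionisation of the hindered propargylic epoxide.

Step 16
Reactants: 20 the epoxy-ynyl butenolide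
Product: 21 (5Z)-3-{(aS)-2-[(2R,4S)-4-(tert-butyldimethylsilyloxy)-2-hydroxy-2,6,6-trimethylcyclohexylidene]ethenyl}-5-[(2E,4E)-2-methyl-5-(pinacolatoboryl)penta-2,4-dien-1-ylidene]furan-2(5H)-one (butenolide on the allene face syn to the C5 oxygen)
Conditions: Pd2(dba)3·CHCl3 (cat.), n-Bu3P (cat.), HCO2H/Et3N, THF, rt
Reagents that add atoms: none
Why: Palladium-catalysed formate hydrogenolysis of a propargylic epoxide: Pd(0) attacks C8 anti to the breaking C6–O bond (SN2′) and the formate-derived hydride replaces palladium with retention, so H8 ends anti and the butenolide syn to the C5 oxygen, turning the C6 centre into the (aS) allene axis while C5 stays fixed.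

Step 17
Reactants: 21 the α-hydroxyallene
Product: 23 (5Z)-3-[(2R,6S,7aR)-6-(tert-butyldimethylsilyloxy)-4,4,7a-trimethyl-2,4,5,6,7,7a-hexahydro-1-benzofuran-2-yl]-5-[(2E,4E)-2-methyl-5-(pinacolatoboryl)penta-2,4-dien-1-ylidene]furan-2(5H)-one, via vinylgold species 22 (not isolated)
Conditions: Ph3PAuNTf2 (5 mol%), CH2Cl2, 0 °C to rt, dark
Reagents that add atoms: none
Why: Ph3PAu+ binds the C7=C8 π-bond of the allene on the side away from the tertiary C5–OH, the hydroxyl oxygen adds to C8 (anti-oxyauration) to give the C7-vinylgold species 22, and protodeauration releases 23 and the catalyst. The closest known reaction type is the gold-catalysed cycloisomerisation of α-hydroxyallenes to 2,5-dihydrofurans with axis-to-centre chirality transfer. The ring is closed in the 5-endo-trig mode by O–C8 bond formation. C8 is the only new stereocentre and is fixed by the allene axis: the oxygen attacks in the plane of C1/C5/C6, so the hydrogen and the butenolide on C8 keep the faces they hold in the (aS)-allene and the butenolide ends anti to the C5 methyl (8R), while C3 and C5 are not touched. The step needs chemoselectivity for the hydroxyallene over the ylidenebutenolide and the dienylboronate, and over ionisation of the tertiary carbinol or Nazarov-type closure of the vinylallene; this should be secured because the only tethered nucleophile sits α to the allene, the butenolide alkene is electron-poor, a C–C closure at C6 would build a spiro centre between two quaternary carbons, and a phosphine-gold(I) catalyst free of Brønsted acid is used in the cold. The cyclohexane must flip so that the C5–O bond lies near the allene plane, a geometry the fused product requires in any case.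

Step 18
Reactants: 23 the dihydrofuran boronate; 8 the dienynyl iodide
Product: 24 the bis(tert-butyldimethylsilyl) ether of the target (both ring hydroxyls as OTBS)
Conditions: Pd(OAc)2/SPhos (cat.), K3PO4 (aq.), THF, rt, dark
Reagents that add atoms: none
Why: Suzuki–Miyaura coupling of the (E)-dienylboronate with the (E)-dienynyl iodide is stereoretentive at both partners and completes the all-E polyene under mild phosphate base.

Step 19
Reactants: 24 the bis-silyl ether
Product: 25 the target, (3S,5R,8R)-furanoid / (3′R)-acetylenic C37 butenolide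
Conditions: HF·pyridine, pyridine, THF, 0 °C to rt, dark
Reagents that add atoms: none
Why: Buffered HF·pyridine cleaves both secondary TBS ethers by fluoride attack at silicon without the strong acid or base that would epimerise C8 or open the ylidenebutenolide.

**Compound list**

1 | (4R,6R)-4-hydroxy-2,2,6-trimethylcyclohexanone ((−)-actinol) | O=C1C(C)(C)C[C@H](O)C[C@H]1C | starting material
2 | (4R,6R)-4-(tert-butyldimethylsilyloxy)-2,2,6-trimethylcyclohexanone | O=C1C(C)(C)C[C@H](O[Si](C)(C)C(C)(C)C)C[C@H]1C | intermediate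
3 | potassium (4R)-4-(tert-butyldimethylsilyloxy)-2,6,6-trimethylcyclohex-1-en-1-olate | CC1=C([O-])C(C)(C)C[C@H](O[Si](C)(C)C(C)(C)C)C1.[K+] | intermediate (not isolated)
4 | (4R)-4-(tert-butyldimethylsilyloxy)-2,6,6-trimethylcyclohex-1-en-1-yl trifluoromethanesulfonate | CC1=C(OS(=O)(=O)C(F)(F)F)C(C)(C)C[C@H](O[Si](C)(C)C(C)(C)C)C1 | intermediate
5 | (E)-3-methylpent-2-en-4-yn-1-ol | C#C/C(C)=C/CO | starting material
6 | (2E)-5-[(4R)-4-(tert-butyldimethylsilyloxy)-2,6,6-trimethylcyclohex-1-en-1-yl]-3-methylpent-2-en-4-yn-1-ol | CC1=C(C#C/C(C)=C/CO)C(C)(C)C[C@H](O[Si](C)(C)C(C)(C)C)C1 | intermediate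
7 | (2E)-5-[(4R)-4-(tert-butyldimethylsilyloxy)-2,6,6-trimethylcyclohex-1-en-1-yl]-3-methylpent-2-en-4-ynal | CC1=C(C#C/C(C)=C/C=O)C(C)(C)C[C@H](O[Si](C)(C)C(C)(C)C)C1 | intermediate
8 | (1E,3E)-1-iodo-4-methyl-6-[(4R)-4-(tert-butyldimethylsilyloxy)-2,6,6-trimethylcyclohex-1-en-1-yl]hexa-1,3-dien-5-yne | CC1=C(C#C/C(C)=C/C=C/I)C(C)(C)C[C@H](O[Si](C)(C)C(C)(C)C)C1 | intermediate
9 | methyl (4R)-4-(tert-butyldimethylsilyloxy)-2,6,6-trimethylcyclohex-1-ene-1-carboxylate | CC1=C(C(=O)OC)C(C)(C)C[C@H](O[Si](C)(C)C(C)(C)C)C1 | intermediate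
10 | [(4R)-4-(tert-butyldimethylsilyloxy)-2,6,6-trimethylcyclohex-1-en-1-yl]methanol | CC1=C(CO)C(C)(C)C[C@H](O[Si](C)(C)C(C)(C)C)C1 | intermediate
11 | [(1R,4S,6R)-4-(tert-butyldimethylsilyloxy)-2,2,6-trimethyl-7-oxabicyclo[4.1.0]heptan-1-yl]methanol | OC[C@]12C(C)(C)C[C@H](O[Si](C)(C)C(C)(C)C)C[C@@]1(C)O2 | intermediate
12 | (1S,4S,6R)-4-(tert-butyldimethylsilyloxy)-2,2,6-trimethyl-7-oxabicyclo[4.1.0]heptane-1-carbaldehyde | O=C[C@]12C(C)(C)C[C@H](O[Si](C)(C)C(C)(C)C)C[C@@]1(C)O2 | intermediate
13 | (1R,4S,6R)-4-(tert-butyldimethylsilyloxy)-1-ethynyl-2,2,6-trimethyl-7-oxabicyclo[4.1.0]heptane | C#C[C@]12C(C)(C)C[C@H](O[Si](C)(C)C(C)(C)C)C[C@@]1(C)O2 | intermediate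
14 | (E)-3-methylpent-2-en-4-ynal | C#C/C(C)=C/C=O | intermediate
15 | 2-[(1E,3E)-4-methylhexa-1,3-dien-5-yn-1-yl]-4,4,5,5-tetramethyl-1,3,2-dioxaborolane | C#C/C(C)=C/C=C/B1OC(C)(C)C(C)(C)O1 | intermediate
16 | propiolic acid | C#CC(=O)O | starting material
17 | (E)-2,3-dibromoprop-2-enoic acid | OC(=O)/C(Br)=C\Br | intermediate
18 | (2E,6E,8E)-2-bromo-6-methyl-9-(4,4,5,5-tetramethyl-1,3,2-dioxaborolan-2-yl)nona-2,6,8-trien-4-ynoic acid | OC(=O)/C(Br)=C\C#C/C(C)=C/C=C/B1OC(C)(C)C(C)(C)O1 | intermediate (not isolated)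
19 | (5Z)-3-bromo-5-[(2E,4E)-2-methyl-5-(4,4,5,5-tetramethyl-1,3,2-dioxaborolan-2-yl)penta-2,4-dien-1-ylidene]furan-2(5H)-one | CC1(C)OB(/C=C/C=C(C)/C=C2/C=C(Br)C(=O)O2)OC1(C)C | intermediate
20 | (5Z)-3-{[(1R,4S,6R)-4-(tert-butyldimethylsilyloxy)-2,2,6-trimethyl-7-oxabicyclo[4.1.0]heptan-1-yl]ethynyl}-5-[(2E,4E)-2-methyl-5-(pinacolatoboryl)penta-2,4-dien-1-ylidene]furan-2(5H)-one | CC1(C)OB(/C=C/C=C(C)/C=C2/C=C(C#C[C@]34C(C)(C)C[C@H](O[Si](C)(C)C(C)(C)C)C[C@@]3(C)O4)C(=O)O2)OC1(C)C | intermediate
21 | (5Z)-3-{(aS)-2-[(2R,4S)-4-(tert-butyldimethylsilyloxy)-2-hydroxy-2,6,6-trimethylcyclohexylidene]ethenyl}-5-[(2E,4E)-2-methyl-5-(pinacolatoboryl)penta-2,4-dien-1-ylidene]furan-2(5H)-one | CC1(C)OB(/C=C/C=C(C)/C=C2/C=C(C=[C@]=C3C(C)(C)C[C@H](O[Si](C)(C)C(C)(C)C)C[C@@]3(C)O)C(=O)O2)OC1(C)C | intermediate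
22 | C7-(triphenylphosphine)gold(I) derivative of 23 (vinylgold) | CC1(C)OB(/C=C/C=C(C)/C=C2/C=C([C@H]3C([Au-][P+](c5ccccc5)(c5ccccc5)c5ccccc5)=C4C(C)(C)C[C@H](O[Si](C)(C)C(C)(C)C)C[C@@]4(C)O3)C(=O)O2)OC1(C)C | intermediate (not isolated)
23 | (5Z)-3-[(2R,6S,7aR)-6-(tert-butyldimethylsilyloxy)-4,4,7a-trimethyl-2,4,5,6,7,7a-hexahydro-1-benzofuran-2-yl]-5-[(2E,4E)-2-methyl-5-(pinacolatoboryl)penta-2,4-dien-1-ylidene]furan-2(5H)-one | CC1(C)OB(/C=C/C=C(C)/C=C2/C=C([C@H]3C=C4C(C)(C)C[C@H](O[Si](C)(C)C(C)(C)C)C[C@@]4(C)O3)C(=O)O2)OC1(C)C | intermediate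
24 | bis(tert-butyldimethylsilyl) ether of the target | CC1=C(C#C/C(C)=C/C=C/C=C/C=C(C)/C=C2/C=C([C@H]3C=C4C(C)(C)C[C@H](O[Si](C)(C)C(C)(C)C)C[C@@]4(C)O3)C(=O)O2)C(C)(C)C[C@H](O[Si](C)(C)C(C)(C)C)C1 | intermediate
25 | target CNP0300047.2 | CC1=C(C#C/C(C)=C/C=C/C=C/C=C(C)/C=C2/C=C([C@H]3C=C4C(C)(C)C[C@H](O)C[C@@]4(C)O3)C(=O)O2)C(C)(C)C[C@H](O)C1 | target

**Totals**

Total step count: 19.
Longest linear sequence: 12 steps (steps 1, 2, 6–10, 15–19 from compound 1).

**Steps most likely to fail, with fallbacks**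

Step 16. The palladium hydride may be delivered to the wrong allenyl terminus, or to the butenolide alkene through a vinylogous η3 species. The allenylpalladium intermediate may also equilibrate and erode the axis. Fallback: setting out from 20, the alkyne is semi-hydrogenated (Zn(Cu/Ag) in MeOH/H2O, or H2 with Lindlar catalyst and quinoline) to the (7Z)-vinyl epoxide F1. A trace of acid (PPTS in CH2Cl2 or very dilute HCl in CHCl3) then triggers the classical epoxide-to-furanoid rearrangement through the allylic cation and returns to the route at 23. This gives up the stereochemical relay: 23 should form together with its C8 epimer, which would be separated by chromatography and re-equilibrated under the same acid.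

Step 17. The tertiary allenyl carbinol may ionise under the Lewis acid, the vinylallene may close in a carbocyclic sense, or the ring flip needed for closure may make the cyclisation slow enough for the axis to racemise. Fallback: setting out from 21, anti-iodoetherification with NIS in CH2Cl2 at 0 °C (5-endo, same axis-to-centre transfer) gives the 3-iodo-2,5-dihydrofuran F2. Reductive removal of the vinylic iodine with Bu3SnH and catalytic Pd(PPh3)4 in THF returns to the route at 23.

Step 18. The aqueous base may open the ylidenebutenolide, the dienylboronate may protodeboronate faster than it transmetalates, and the polyene may isomerise. Fallback: a base-free Stille union of the same bond with reversed polarity. Setting out from 23, iododeboronation with NaI and chloramine-T in aqueous THF gives the dienyl iodide F3 with retention. Setting out from 7, chromium(II) stannyl-olefination (Bu3SnCHBr2, CrCl2, LiI, THF) gives the dienynyl stannane F4. Coupling of F3 and F4 with Pd2(dba)3/AsPh3 in NMP at rt returns to the route at 24.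

**Further compounds**

F1 | step 16 | (5Z)-3-{(Z)-2-[(1S,4S,6R)-4-(tert-butyldimethylsilyloxy)-2,2,6-trimethyl-7-oxabicyclo[4.1.0]heptan-1-yl]ethenyl}-5-[(2E,4E)-2-methyl-5-(pinacolatoboryl)penta-2,4-dien-1-ylidene]furan-2(5H)-one | CC1(C)OB(/C=C/C=C(C)/C=C2/C=C(/C=C\[C@]34C(C)(C)C[C@H](O[Si](C)(C)C(C)(C)C)C[C@@]3(C)O4)C(=O)O2)OC1(C)C
F2 | step 17 | 3-iodo derivative of 23 (iodine on C7 of the dihydrofuran) | CC1(C)OB(/C=C/C=C(C)/C=C2/C=C([C@H]3C(I)=C4C(C)(C)C[C@H](O[Si](C)(C)C(C)(C)C)C[C@@]4(C)O3)C(=O)O2)OC1(C)C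
F3 | step 18 | (5Z)-3-[(2R,6S,7aR)-6-(tert-butyldimethylsilyloxy)-4,4,7a-trimethyl-2,4,5,6,7,7a-hexahydro-1-benzofuran-2-yl]-5-[(2E,4E)-5-iodo-2-methylpenta-2,4-dien-1-ylidene]furan-2(5H)-one | I/C=C/C=C(C)/C=C1/C=C([C@H]2C=C3C(C)(C)C[C@H](O[Si](C)(C)C(C)(C)C)C[C@@]3(C)O2)C(=O)O1
F4 | step 18 | tributyl{(1E,3E)-4-methyl-6-[(4R)-4-(tert-butyldimethylsilyloxy)-2,6,6-trimethylcyclohex-1-en-1-yl]hexa-1,3-dien-5-yn-1-yl}stannane | CC1=C(C#C/C(C)=C/C=C/[Sn](CCCC)(CCCC)CCCC)C(C)(C)C[C@H](O[Si](C)(C)C(C)(C)C)C1
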